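The numbers of this flask are those of an exercise; no experiment stands behind them.

Early on, starting material has two exits, and what matters is how much of it reaches target and how long target then survives.

in all of them: capture agent 0.0250 M

|  | starting material | time | remark |
|---|---|---|---|
| west | 0.25 M | 8.0 h | a closed flask charged with all of it at once and left for 8.0 h |
| east | 0.25 M (fed, over 6.40 h) | 8.0 h | all but starting material at the start; starting material goes in evenly over 6.40 h, the run ends at 8.0 h |
| south-west | 0.25 M |  | a single well-mixed tank run continuously and read at steady state, 8.0 h in it on average |

    intermediate C ⇌ intermediate D (K1 = 3.01, k1 = 0.0191 min⁻¹)
    intermediate A ⇌ intermediate B (K2 = 38, k2 = 0.0729 min⁻¹)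
    capture agent + intermediate B → trapped intermediate (k3 = 0.0211 M⁻¹ min⁻¹)
    target → over-reaction product (k4 = 0.00443 min⁻¹)
    starting material → target (k5 = 0.0151 min⁻¹)
    starting material ⇌ intermediate A (K6 = 0.255, k6 = 0.00421 min⁻¹)
    intermediate A → intermediate C (k7 = 0.120 min⁻¹)

* the set-up with the highest amount of target at the outlet or at the end, in percent of the starting material put in ("none" if the first two lie within 2 percentage points) (west / east / south-west / none)
* amount of target at the outlet or at the end, in percent of the starting material put in, west
* amount of target at the outlet or at the end, in percent of the starting material put in, east
* amount of target at the outlet or at the end, in percent of the starting material put in, south-west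

- the stated concentrations are those of everything mixed, before any reaction; amounts are the same in each set-up
- the feed brings no volume worth counting
- run time (west): 8.0 h

I read the scheme line by line. Intermediate C and intermediate D exchange with each other and give nothing back to target, so I set them aside. Intermediate B returns to intermediate A at 0.00192 min⁻¹, but capture takes it at 5.28 × 10⁻⁴ min⁻¹, which is less, so I drop capture. Target is lost at k4 c(target), which is first order, so I go to logarithms. Target falls by one power of ten in 8.65 h, and I call this the decade time of target.

Starting material goes to target with a selectivity of 78.2%, and it waits 0.863 h on average. Intermediate A returns to starting material at 0.0165 min⁻¹, less than the 0.193 min⁻¹ at which it goes on, so in this reckoning I count that branch as lost to target.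

Now I reckon ages. In west, I take target as 0.825 decades old on average, which leaves 11.7%. In east, I take the middle of the dose as 0.455 decades old, which leaves 27.5%. That is one mean age for a spread of ages, so I hold it as a low estimate. South-west has no single age, so I use the tank balance, which gives 22.6%.

The forecast says 12.6% for west, 30.4% for east and 23% for south-west, with east best, since “the evenly fed run has the youngest target at the end”. On each set-up it stands above my figure, on east by 2.9 percentage points.

The simulation gives 12.5% for west, 30.4% for east and 23.0% for south-west, so east is best.

West's target goes from 34.8% at 4.00 h to 12.5% at 8.00 h, a fall of 0.445 decades, against 0.462 from the decade time. East, read on to 20 h, has 1.39 decades more, which takes 30.4% to 1.25%, and the reading there is 1.41%. With the dose pressed into a shorter feed, east gives 17.4%, less than south-west's 23.0%.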